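**Retrosynthetic overview**

1. The (S)-lactol is released last from its (R)-1-phenylethyl acetal, whose separable epimers resolve the only stereocentre. Before that, ring C (the seven-membered ester/ether ring) is closed by lactonisation of the ring A acid onto the B2 hydroxyl. Ring D (the hydroxy lactone) closes by itself once the B5 acid and the aldehyde on B6 are unmasked.
2. The strategy rests on ring B being a beta-resorcylate: ether oxygen on B1, oxygen on B2 and B4, CH at B3, carboxyl carbon on B5, aldehyde-level carbon on B6. B3–B4–B5 plus the lactone carbon are therefore an acetoacetate, and B2–B1–B6 plus the lactol carbon are a four-carbon keto ester already bound to ring A through the ether oxygen.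
3. Key disconnections: B2–B3 (Claisen acylation of an acetoacetate dianion by an aryloxy methoxy enoate) and B5–B6 (aromatising addition–elimination). tert-Butyl acetoacetate is used so that one acid treatment later frees both acids.
4. The enoate comes from the ring A phenol by Rh2(OAc)4-catalysed carbenoid O–H insertion of a diazo keto ester and enol O-methylation. The ring A phenol comes from orsellinic acid (tert-butyl ester, 4-O-methylation, ortho-formylation, acetal).
5. Ring order: A (from orsellinic acid), then B (key step), then D (acid deprotection), then C (lactonisation).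

Key step: step 8

Remarks
- ArO– stands for the ring A unit 2-(tert-butoxycarbonyl)-6-(dimethoxymethyl)-5-methoxy-3-methylphenoxy.
- Assumption: a 3-hydroxyphthalide lactol can epimerise through its open formyl acid form under acid or base; the single enantiomer is taken to hold its configuration under the neutral, aprotic conditions of the last step and a cold, neutral isolation.
- Assumption: the two acetal epimers obtained after lactonisation are separable on silica; their configuration would be assigned by X-ray crystallography.

**Route**

Step 1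
Reactants: 1 orsellinic acid (2,4-dihydroxy-6-methylbenzoic acid)
Product: 2 tert-butyl 2,4-dihydroxy-6-methylbenzoate
Conditions: O-tert-butyl-N,N'-diisopropylisourea (3 equiv), CH2Cl2, rt
Reagents that add atoms: O-tert-butyl-N,N'-diisopropylisourea, CC(C)NC(=NC(C)C)OC(C)(C)C
Why: Esterification by tert-butyl transfer from the protonated isourea should touch only the carboxylic acid, the one group acidic enough to activate the reagent, and room temperature avoids decarboxylation of the resorcylic acid.

Step 2
Reactants: 2 tert-butyl 2,4-dihydroxy-6-methylbenzoate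
Product: 3 tert-butyl 2-hydroxy-4-methoxy-6-methylbenzoate
Conditions: MeI (1.1 equiv), K2CO3, acetone, rt
Reagents that add atoms: iodomethane, CI
Why: Williamson etherification should be selective because the 2-OH is held in a hydrogen bond to the ester carbonyl, so one equivalent of MeI methylates the free 4-OH.

Step 3
Reactants: 3 tert-butyl 2-hydroxy-4-methoxy-6-methylbenzoate
Product: 4 tert-butyl 3-formyl-2-hydroxy-4-methoxy-6-methylbenzoate
Conditions: MgCl2, Et3N, (CH2O)n, MeCN, reflux; dilute HCl work-up
Reagents that add atoms: paraformaldehyde (formaldehyde), C=O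
Why: In the Casnati–Skattebøl ortho-formylation the magnesium phenoxide delivers formaldehyde only to a carbon ortho to its oxygen, of which C3 is the single free one, a second formaldehyde then oxidises the benzylic alkoxide by hydride transfer, and the basic medium spares the tert-butyl ester that acid-based formylations would cleave.

Step 4
Reactants: 4 tert-butyl 3-formyl-2-hydroxy-4-methoxy-6-methylbenzoate
Product: 5 tert-butyl 3-(dimethoxymethyl)-2-hydroxy-4-methoxy-6-methylbenzoate
Conditions: HC(OMe)3, MeOH, TsOH (cat.), rt; Et3N quench
Reagents that add atoms: trimethyl orthoformate, COC(OC)OC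
Why: Acid-catalysed acetalisation driven by the orthoformate should mask the aldehyde before the carbanion chemistry of step 8, and the phenol keeps its hydrogen bond to the ester so little stabilisation is lost.

Step 5
Reactants: 6 methyl 4,4-dimethoxy-3-oxobutanoate
Product: 7 methyl 2-diazo-4,4-dimethoxy-3-oxobutanoate
Conditions: 4-acetamidobenzenesulfonyl azide, Et3N, MeCN, 0 °C to rt
Reagents that add atoms: 4-acetamidobenzenesulfonyl azide, CC(=O)Nc1ccc(cc1)S(=O)(=O)N=[N+]=[N-]
Why: Regitz diazo transfer to the active methylene of a beta-keto ester is routine and leaves the acetal alone.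

Step 6
Reactants: 5 tert-butyl 3-(dimethoxymethyl)-2-hydroxy-4-methoxy-6-methylbenzoate; 7 methyl 2-diazo-4,4-dimethoxy-3-oxobutanoate
Product: 8 methyl 2-(ArO)-4,4-dimethoxy-3-oxobutanoate (racemic, enolisable)
Conditions: Rh2(OAc)4 (2 mol %), ClCH2CH2Cl, 70 °C, slow addition of 7
Reagents that add atoms: none
Why: Carbenoid O–H insertion catalysed by Rh2(OAc)4 (oxonium ylide, then proton shift) should join the four-carbon unit to the ring A oxygen under neutral conditions that spare both acetals, and hydrogen-bonded salicylate-type phenols are known to undergo it.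

Step 7
Reactants: 8 methyl 2-(ArO)-4,4-dimethoxy-3-oxobutanoate
Product: 9 methyl (2Z)-2-(ArO)-3,4,4-trimethoxybut-2-enoate (the 2E isomer, if formed, is carried along and reacts alike)
Conditions: Cs2CO3, Me2SO4, DMF, 0 °C to rt
Reagents that add atoms: dimethyl sulfate, COS(=O)(=O)OC
Why: O-alkylation of the beta-keto ester enolate is expected because a caesium enolate in DMF meets a hard sulfate electrophile and C-methylation would have to build a quaternary carbon bearing OAr; the step removes the acidic C–H and turns the ketone carbon into a vinylogous ester carbon with a leaving group.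

Step 8
Reactants: 9 methyl (2Z)-2-(ArO)-3,4,4-trimethoxybut-2-enoate; 10 tert-butyl acetoacetate
Product: 12 tert-butyl 3-(ArO)-2-(dimethoxymethyl)-4,6-dihydroxybenzoate, via tert-butyl 6-(ArO)-7,8,8-trimethoxy-3,5-dioxooct-6-enoate 11 (not isolated)
Conditions: 10 (3 equiv), NaH then n-BuLi, THF, 0 °C; 9, −78 to 0 °C; AcOH; then Mg(OMe)2, MeOH, rt to 50 °C; cold aq. NH4Cl
Reagents that add atoms: none
Why: The dianion of 10 adds through its terminal carbon to the methyl ester carbonyl of 9 and methoxide leaves (crossed Claisen, bond B2–B3) to give 11; under Mg(OMe)2 the magnesium chelate of the beta-keto ester then attacks the methoxy-bearing alkene carbon through its central carbon (bond B5–B6), methoxide is expelled, and enolisation of the B2 and B4 ketones gives the arene. The closest known chemistry is the acylation of beta-keto ester dianions by esters to 3,5-diketo esters, their base-mediated cyclisation to resorcylates, and the [3+3] condensation of 1,3-dicarbonyl dianion equivalents with 3-alkoxy enones. Ring B closes 6-endo-trig by addition–elimination at the vinylogous ester carbon; no stereocentre is formed and the alkene geometry is lost on aromatisation, so either isomer of 9 serves. In the Claisen stage the terminal carbanion is the more basic and nucleophilic site of the dianion, it should attack the carbonyl and not the beta carbon because that carbon is fully substituted and donor-stabilised, and 9 has no acidic C–H next to its ester. The ring A ester is a tert-butyl ester between two ortho substituents and both acetals are base-stable, so they should be spectators. C-cyclisation should beat O-cyclisation because the magnesium ion ties up the enolate oxygens, and any 4-pyranone formed is reopened by methoxide and funnelled to the arene.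

Step 9
Reactants: 12 tert-butyl 3-(ArO)-2-(dimethoxymethyl)-4,6-dihydroxybenzoate
Product: 13 3-formyl-4-methoxy-6-methyl-2-[(3,5,7-trihydroxy-1-oxo-1,3-dihydro-2-benzofuran-4-yl)oxy]benzoic acid (racemic lactol)
Conditions: TFA/H2O (9:1), CH2Cl2, 0 °C to rt
Reagents that add atoms: water, O
Why: Acidolysis should cleave both tert-butyl esters by E1 loss of isobutene and hydrolyse both acetals, and the B5 acid then adds to the aldehyde on B6 (5-exo-trig) to close ring D as the lactol, formed racemic with no control.

Step 10
Reactants: 13 seco acid with free lactol; 14 (R)-1-phenylethanol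
Product: 15 3-formyl-4-methoxy-6-methyl-2-({5,7-dihydroxy-1-oxo-3-[(1R)-1-phenylethoxy]-1,3-dihydro-2-benzofuran-4-yl}oxy)benzoic acid (both epimers at the acetal carbon)
Conditions: 14 (5 equiv), PPTS (cat.), 4 Å MS, toluene, 60 °C
Reagents that add atoms: none
Why: Pseudo-ester formation of a 3-hydroxyphthalide under mild acid exchanges the lactol OH for OR through the open formyl acid or the cyclic oxocarbenium ion, while the di-ortho-substituted ring A acid should not esterify and the weak acid should not ionise the benzylic alcohol, so its (R) centre is kept and the acetal carbon forms as both epimers.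

Step 11
Reactants: 15 pseudo-ester acid (epimer mixture)
Product: 16 the (S)-acetal depsidone: the target carrying (1R)-1-phenylethyl on the lactol oxygen, (S) at the acetal carbon
Conditions: DCC, CH2Cl2/THF (high dilution), rt; chromatography on silica
Reagents that add atoms: none
Why: Carbodiimide lactonisation as used for depsidones activates the only free carboxyl, on ring A, which the adjacent B2 hydroxyl captures in a 7-exo-trig closure of ring C (the B4 hydroxyl is out of reach), and chromatography then separates 16 from its (R)-acetal epimer, which could be re-equilibrated at the acetal carbon with PPTS and 14 and put through the separation again.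

Step 12
Reactants: 16 (S)-acetal depsidone
Product: 17 the target, (1S)-1,4-dihydroxy-10-methoxy-8-methyl-3,7-dioxo-1,3-dihydro-7H-isobenzofuro[4,5-b][1,4]benzodioxepine-11-carbaldehyde
Conditions: H2 (1 atm), 10% Pd/C, EtOAc, rt, stopped after one equivalent of H2
Reagents that add atoms: none
Why: Hydrogenolysis of the benzylic C–O bond on the unhindered 1-phenylethyl side should give ethylbenzene and the lactol without breaking either C–O bond of the acetal carbon, so the (S) configuration fixed by the separation is retained.

**Compound list**

1 | orsellinic acid | Cc1cc(O)cc(O)c1C(=O)O | starting material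
2 | tert-butyl 2,4-dihydroxy-6-methylbenzoate | Cc1cc(O)cc(O)c1C(=O)OC(C)(C)C | intermediate
3 | tert-butyl 2-hydroxy-4-methoxy-6-methylbenzoate | COc1cc(C)c(C(=O)OC(C)(C)C)c(O)c1 | intermediate
4 | tert-butyl 3-formyl-2-hydroxy-4-methoxy-6-methylbenzoate | COc1cc(C)c(C(=O)OC(C)(C)C)c(O)c1C=O | intermediate
5 | tert-butyl 3-(dimethoxymethyl)-2-hydroxy-4-methoxy-6-methylbenzoate | COc1cc(C)c(C(=O)OC(C)(C)C)c(O)c1C(OC)OC | intermediate
6 | methyl 4,4-dimethoxy-3-oxobutanoate | COC(=O)CC(=O)C(OC)OC | starting material
7 | methyl 2-diazo-4,4-dimethoxy-3-oxobutanoate | COC(=O)C(=[N+]=[N-])C(=O)C(OC)OC | intermediate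
8 | methyl 2-[2-(tert-butoxycarbonyl)-6-(dimethoxymethyl)-5-methoxy-3-methylphenoxy]-4,4-dimethoxy-3-oxobutanoate | COC(=O)C(Oc1c(C(OC)OC)c(OC)cc(C)c1C(=O)OC(C)(C)C)C(=O)C(OC)OC | intermediate
9 | methyl (2Z)-2-[2-(tert-butoxycarbonyl)-6-(dimethoxymethyl)-5-methoxy-3-methylphenoxy]-3,4,4-trimethoxybut-2-enoate | COC(=O)/C(Oc1c(C(OC)OC)c(OC)cc(C)c1C(=O)OC(C)(C)C)=C(/OC)C(OC)OC | intermediate
10 | tert-butyl acetoacetate | CC(=O)CC(=O)OC(C)(C)C | starting material
11 | tert-butyl (6Z)-6-[2-(tert-butoxycarbonyl)-6-(dimethoxymethyl)-5-methoxy-3-methylphenoxy]-7,8,8-trimethoxy-3,5-dioxooct-6-enoate (not isolated) | CC(C)(C)OC(=O)CC(=O)CC(=O)/C(Oc1c(C(OC)OC)c(OC)cc(C)c1C(=O)OC(C)(C)C)=C(/OC)C(OC)OC | intermediate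
12 | tert-butyl 3-[2-(tert-butoxycarbonyl)-6-(dimethoxymethyl)-5-methoxy-3-methylphenoxy]-2-(dimethoxymethyl)-4,6-dihydroxybenzoate | CC(C)(C)OC(=O)c1c(O)cc(O)c(Oc2c(C(OC)OC)c(OC)cc(C)c2C(=O)OC(C)(C)C)c1C(OC)OC | intermediate
13 | 3-formyl-4-methoxy-6-methyl-2-[(3,5,7-trihydroxy-1-oxo-1,3-dihydro-2-benzofuran-4-yl)oxy]benzoic acid (racemic lactol) | COc1cc(C)c(C(=O)O)c(Oc2c(O)cc(O)c3c2C(O)OC3=O)c1C=O | intermediate
14 | (R)-1-phenylethanol | C[C@@H](O)c1ccccc1 | starting material
15 | 3-formyl-4-methoxy-6-methyl-2-({5,7-dihydroxy-1-oxo-3-[(1R)-1-phenylethoxy]-1,3-dihydro-2-benzofuran-4-yl}oxy)benzoic acid (both acetal epimers) | COc1cc(C)c(C(=O)O)c(Oc2c(O)cc(O)c3c2C(O[C@H](C)c4ccccc4)OC3=O)c1C=O | intermediate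
16 | (S)-acetal depsidone, O-[(1R)-1-phenylethyl] derivative of the target | COc1cc(C)c2c(c1C=O)Oc1c(cc(O)c3c1[C@@H](O[C@H](C)c4ccccc4)OC3=O)OC2=O | intermediate
17 | (1S)-1,4-dihydroxy-10-methoxy-8-methyl-3,7-dioxo-1,3-dihydro-7H-isobenzofuro[4,5-b][1,4]benzodioxepine-11-carbaldehyde | COc1cc(C)c2c(c1C=O)Oc1c(cc(O)c3c1[C@@H](O)OC3=O)OC2=O | target

**Step count**

Total: 12 steps. Longest linear sequence: 11 steps (1 to 17 through steps 1–4 and 6–12).

**Steps most likely to fail**

Step 8. The Claisen acylation may be slow at the donor-substituted ester carbonyl, the dianion may instead remove the proton on the acetal-bearing carbon, or the diketo ester may cyclise through oxygen. The fallback sets out from 9 and comes back at 11. Saponification of 9 (LiOH, THF/MeOH/H2O) would give the (2Z)-2-(ArO)-3,4,4-trimethoxybut-2-enoic acid F1. 1,1'-Carbonyldiimidazole in THF would convert it to the acyl imidazolide F2. This more electrophilic donor would acylate the lithium dienolate of 2,2,6-trimethyl-4H-1,3-dioxin-4-one (LiN(SiMe3)2, THF, −78 °C) at its methyl carbon to give the keto dioxinone F3. Heating F3 in toluene with tert-butanol (110 °C) would release acetone and an acyl ketene that the alcohol traps, giving 11, which is cyclised to 12 with Mg(OMe)2 as in the second stage of step 8.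

Step 12. The ring A aldehyde or the open form of the lactol may be reduced, the benzylic acetal C–O bond on ring B may be cleaved, or the lactol may epimerise on the catalyst. The fallback sets out from 13 and comes back at 17. Acetalisation of 13 with (R)-1-(2-nitrophenyl)ethanol (PPTS, 4 Å MS, toluene) would give the photolabile pseudo-ester acid F4 as both acetal epimers. DCC lactonisation and chromatography would give the (S)-acetal depsidone F5 and its (R)-acetal epimer F6. Irradiation of F5 at 365 nm in neutral MeCN would release 17 through the aci-nitro rearrangement, which breaks the C–O bond on the auxiliary side only, with no hydrogen and no acid or base.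

Step 6. Insertion into the hindered, hydrogen-bonded phenol O–H may be outrun by carbene dimerisation or by attack of the carbenoid on the acetal oxygens. The fallback sets out from 5 and comes back at 8; step 5 and compound 7 are then not needed. Williamson etherification of 5 with methyl bromoacetate (K2CO3, DMF) would give the methyl (ArO)acetate F7. Crossed Claisen acylation of its lithium enolate with methyl dimethoxyacetate (LiN(SiMe3)2, THF, −78 °C, acylating ester present from the start) would give 8.

**Further compounds**

F1 | step 8 | (2Z)-2-[2-(tert-butoxycarbonyl)-6-(dimethoxymethyl)-5-methoxy-3-methylphenoxy]-3,4,4-trimethoxybut-2-enoic acid | OC(=O)/C(Oc1c(C(OC)OC)c(OC)cc(C)c1C(=O)OC(C)(C)C)=C(/OC)C(OC)OC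
F2 | step 8 | acyl imidazolide of F1 | O=C(n2ccnc2)/C(Oc1c(C(OC)OC)c(OC)cc(C)c1C(=O)OC(C)(C)C)=C(/OC)C(OC)OC
F3 | step 8 | 6-{(3Z)-3-[2-(tert-butoxycarbonyl)-6-(dimethoxymethyl)-5-methoxy-3-methylphenoxy]-4,5,5-trimethoxy-2-oxopent-3-en-1-yl}-2,2-dimethyl-4H-1,3-dioxin-4-one | CC1(C)OC(CC(=O)/C(Oc2c(C(OC)OC)c(OC)cc(C)c2C(=O)OC(C)(C)C)=C(/OC)C(OC)OC)=CC(=O)O1
F4 | step 12 | 3-formyl-4-methoxy-6-methyl-2-({5,7-dihydroxy-3-[(1R)-1-(2-nitrophenyl)ethoxy]-1-oxo-1,3-dihydro-2-benzofuran-4-yl}oxy)benzoic acid (both acetal epimers) | COc1cc(C)c(C(=O)O)c(Oc2c(O)cc(O)c3c2C(O[C@H](C)c4ccccc4[N+](=O)[O-])OC3=O)c1C=O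
F5 | step 12 | (S)-acetal depsidone, O-[(1R)-1-(2-nitrophenyl)ethyl] derivative of the target | COc1cc(C)c2c(c1C=O)Oc1c(cc(O)c3c1[C@@H](O[C@H](C)c4ccccc4[N+](=O)[O-])OC3=O)OC2=O
F6 | step 12 | (R)-acetal epimer of F5 | COc1cc(C)c2c(c1C=O)Oc1c(cc(O)c3c1[C@H](O[C@H](C)c4ccccc4[N+](=O)[O-])OC3=O)OC2=O
F7 | step 6 | methyl 2-[2-(tert-butoxycarbonyl)-6-(dimethoxymethyl)-5-methoxy-3-methylphenoxy]acetate | COC(=O)COc1c(C(OC)OC)c(OC)cc(C)c1C(=O)OC(C)(C)C
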